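**Strategy.** The 3(2H)-furanone (ring atoms O, C10, C1, C2, C3; germacrane numbering) is grown from a three-membered ring. A Sharpless-derived alkynyl oxirane (O, C10, C1) undergoes gold-catalysed methanolytic ring expansion in which the oxirane oxygen, held on the quaternary stereocentre C10, is transferred from C1 to the distal alkyne carbon C3. The step exploits the C10–O bond of the furanone and the C2≡C3 unsaturation, so the epoxidation-derived configuration at C10 enters the five-membered ring untouched; DDQ then adjusts C1 to the ketone. The precursor is a (Z)-enynyl oxirane from a Sonogashira coupling. The 10-membered carbocycle is closed late at C6–C7 by chromium-mediated allylation from an α-(bromomethyl)butenolide.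

Key step: step 9

Remark on numbering: C1 ketone carbon, C2=C3 enol ether, C4(C15 methyl)=C5, C6 acyloxy carbon, C7, C8 lactone carbinol, C9 methylene, C10 quaternary carbon (C14 methyl), C11/C12/C13 lactone α-carbon, carbonyl and exocyclic methylene.

Step 1
Reactants: 1 (2R)-2-ethenyloxirane
Product: 2 (3S)-hex-1-en-5-yn-3-ol
Conditions: LiC≡CH·H2NCH2CH2NH2, DMSO, 0 °C → rt; then H2O
Reagents that add atoms: lithium acetylide–ethylenediamine complex, [Li+].[C-]#C.NCCN
Why: Epoxide alkynylation by SN2 attack at the unsubstituted oxirane carbon, so the C8 carbinol centre (S) is carried over unchanged from 1.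

Step 2
Reactants: 2 (3S)-hex-1-en-5-yn-3-ol
Product: 3 tert-butyl[(3S)-hex-1-en-5-yn-3-yloxy]dimethylsilane
Conditions: TBSCl, imidazole, DMF, rt
Reagents that add atoms: tert-butyldimethylsilyl chloride, C[Si](C)(Cl)C(C)(C)C
Why: Imidazole-promoted silylation masks the C8 hydroxyl as a non-participating ether for the aluminium, titanium and gold steps.

Step 3
Reactants: 3 tert-butyl[(3S)-hex-1-en-5-yn-3-yloxy]dimethylsilane
Product: 5 (2E,5S)-5-(tert-butyldimethylsilyloxy)-3-methylhepta-2,6-dien-1-ol, via alkenyldimethylalane 4 (not isolated)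
Conditions: Me3Al, Cp2ZrCl2 (20 mol %), CH2Cl2, 0 °C → rt; then n-BuLi, (CH2O)n, THF, −78 °C → rt; H2O
Reagents that add atoms: trimethylaluminium, C[Al](C)C; formaldehyde (from paraformaldehyde), C=O
Why: Negishi carboalumination adds Me–Al syn and regioselectively across the terminal alkyne (the vinyl group is inert), and hydroxymethylation of the aluminate with retention gives the E trisubstituted allylic alcohol.

Step 4
Reactants: 5 (2E,5S)-5-(tert-butyldimethylsilyloxy)-3-methylhepta-2,6-dien-1-ol
Product: 6 [(2R,3R)-3-[(2S)-2-(tert-butyldimethylsilyloxy)but-3-en-1-yl]-3-methyloxiran-2-yl]methanol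
Conditions: Ti(OiPr)4, D-(−)-diethyl tartrate, t-BuOOH, 4 Å molecular sieves, CH2Cl2, −20 °C
Reagents that add atoms: tert-butyl hydroperoxide, CC(C)(C)OO
Why: Sharpless asymmetric epoxidation of the E allylic alcohol is reagent-controlled and should set C10 (R) and C1 (R), as for geraniol-type substrates with the D-tartrate.

Step 5
Reactants: 6 [(2R,3R)-3-[(2S)-2-(tert-butyldimethylsilyloxy)but-3-en-1-yl]-3-methyloxiran-2-yl]methanol
Product: 8 tert-butyl{[(2S)-1-[(2R,3R)-3-ethynyl-2-methyloxiran-2-yl]but-3-en-2-yl]oxy}dimethylsilane, via epoxy aldehyde 7 (not isolated)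
Conditions: Dess–Martin periodinane, CH2Cl2, 0 °C; then MeOH, K2CO3, dimethyl (1-diazo-2-oxopropyl)phosphonate, 0 °C → rt
Reagents that add atoms: dimethyl (1-diazo-2-oxopropyl)phosphonate, CC(=O)C(=[N+]=[N-])P(=O)(OC)OC
Why: Dess–Martin oxidation followed in the same flask by Ohira–Bestmann (Seyferth–Gilbert) homologation gives the terminal alkyne under mild carbonate conditions that leave the oxirane intact.

Step 6
Reactants: 9 but-2-yn-1-ol
Product: 10 (2Z)-3-iodobut-2-en-1-ol
Conditions: NaAlH2(OCH2CH2OMe)2, THF, 0 °C → rt; then I2, −78 °C; H2O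
Reagents that add atoms: iodine, II
Why: Hydroxyl-directed trans-hydroalumination places aluminium at C3 and iodinolysis with retention gives the Z vinyl iodide (iodine cis to CH2OH), which encodes the C4=C5 geometry.

Step 7
Reactants: 10 (2Z)-3-iodobut-2-en-1-ol
Product: 11 (2Z)-3-iodobut-2-en-1-yl acetate
Conditions: Ac2O, pyridine, DMAP (cat.), CH2Cl2, 0 °C
Reagents that add atoms: acetic anhydride, CC(=O)OC(C)=O
Why: Acetylation turns the allylic hydroxyl into an ester oxygen that cannot add to the gold-activated alkyne in step 9.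

Step 8
Reactants: 8 tert-butyl{[(2S)-1-[(2R,3R)-3-ethynyl-2-methyloxiran-2-yl]but-3-en-2-yl]oxy}dimethylsilane; 11 (2Z)-3-iodobut-2-en-1-yl acetate
Product: 12 (2Z)-5-[(2R,3R)-3-[(2S)-2-(tert-butyldimethylsilyloxy)but-3-en-1-yl]-3-methyloxiran-2-yl]-3-methylpent-2-en-4-yn-1-yl acetate
Conditions: Pd(PPh3)2Cl2 (cat.), CuI (cat.), Et3N, THF, rt
Reagents that add atoms: none
Why: Sonogashira coupling joins alkyne and vinyl iodide with retention of the Z geometry, oxidative addition to the vinyl iodide at room temperature being faster than ionization of the propargylic oxirane or allylic acetate by zerovalent palladium.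

Step 9
Reactants: 12 (2Z)-5-[(2R,3R)-3-[(2S)-2-(tert-butyldimethylsilyloxy)but-3-en-1-yl]-3-methyloxiran-2-yl]-3-methylpent-2-en-4-yn-1-yl acetate
Product: 14 (2Z)-3-[(4S,5R)-5-[(2S)-2-(tert-butyldimethylsilyloxy)but-3-en-1-yl]-4-methoxy-5-methyl-4,5-dihydrofuran-2-yl]but-2-en-1-yl acetate, via methoxy alcohol 13 (not isolated)
Conditions: Ph3PAuNTf2 (5 mol %), MeOH (10 equiv), CH2Cl2, 0 °C → rt
Reagents that add atoms: methanol, CO
Why: Cationic gold activates the substrate, methanol opens the oxirane at the propargylic carbon C1 with inversion while the C10–O bond stays intact, and the released C10 oxygen adds to the gold-bound alkyne at C3, protodeauration closing the cycle. The closest known reaction type is the gold-catalysed alkoxylative cycloisomerization of alkynyl oxiranes to 3-alkoxy-2,3-dihydrofurans (the intermediates of the furan synthesis), which should stop at the dihydrofuran here because C10 is quaternary. The one ring closed is the five-membered ring, by 5-endo-dig O–C3 bond formation; O, C10 and C1 of the oxirane are kept and C2 and C3 are inserted, a ring expansion by two atoms. C10 (R) is not touched and stems from the epoxidation of step 4, and the new C1 centre (S expected from anti opening) is of no consequence because it becomes the ketone in step 10. The selectivity needed is opening at C1 and not at C10; methanolysis at C10 would give a constitutional isomer that cannot close 5-endo, so it would cost material but could not erode the configuration of 14. The acetate at C6 excludes competing 5-exo attack of the C6 oxygen on C3.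

Step 10
Reactants: 14 (2Z)-3-[(4S,5R)-5-[(2S)-2-(tert-butyldimethylsilyloxy)but-3-en-1-yl]-4-methoxy-5-methyl-4,5-dihydrofuran-2-yl]but-2-en-1-yl acetate
Product: 15 (2Z)-3-[(5R)-5-[(2S)-2-(tert-butyldimethylsilyloxy)but-3-en-1-yl]-5-methyl-4-oxo-4,5-dihydrofuran-2-yl]but-2-en-1-yl acetate
Conditions: DDQ, CH2Cl2/pH 7 buffer, 0 °C → rt
Reagents that add atoms: water, O
Why: DDQ oxidation of an activated allylic ether: hydride abstraction from C1–H (allylic to the enol ether, α to OMe) gives a 3-methoxyfuranium ion that water converts to the ketone with loss of methanol, C10 being unaffected.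

Step 11
Reactants: 15 (2Z)-3-[(5R)-5-[(2S)-2-(tert-butyldimethylsilyloxy)but-3-en-1-yl]-5-methyl-4-oxo-4,5-dihydrofuran-2-yl]but-2-en-1-yl acetate
Product: 16 (2R)-2-[(2S)-2-hydroxybut-3-en-1-yl]-5-[(2Z)-4-hydroxybut-2-en-2-yl]-2-methylfuran-3(2H)-one
Conditions: HCl (from AcCl, 0.3 equiv), MeOH, 0 °C → rt
Reagents that add atoms: none
Why: Acid-catalysed methanolysis (desilylation and transesterification of the acetate) frees both hydroxyls, the vinylogous-ester furanone being stable to dilute acid.

Step 12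
Reactants: 16 (2R)-2-[(2S)-2-hydroxybut-3-en-1-yl]-5-[(2Z)-4-hydroxybut-2-en-2-yl]-2-methylfuran-3(2H)-one
Product: 17 (2Z)-3-[(5R)-5-[(2S)-2-hydroxybut-3-en-1-yl]-5-methyl-4-oxo-4,5-dihydrofuran-2-yl]but-2-enal
Conditions: TEMPO (cat.), PhI(OAc)2, CH2Cl2, rt
Reagents that add atoms: none
Why: The oxoammonium (TEMPO) oxidation is selective for the primary allylic alcohol over the secondary C8 carbinol and mild enough to keep the Z enal.

Step 13
Reactants: 17 (2Z)-3-[(5R)-5-[(2S)-2-hydroxybut-3-en-1-yl]-5-methyl-4-oxo-4,5-dihydrofuran-2-yl]but-2-enal; 18 2-(bromomethyl)prop-2-enoic acid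
Product: 20 (2S)-1-[(2R)-2-methyl-3-oxo-5-[(2Z)-4-oxobut-2-en-2-yl]-2,3-dihydrofuran-2-yl]but-3-en-2-yl 2-(bromomethyl)prop-2-enoate, via acid chloride 19 (not isolated)
Conditions: 18, (COCl)2, DMF (cat.), CH2Cl2, 0 °C → rt; then 17, 2,6-lutidine, CH2Cl2, −40 → 0 °C
Reagents that add atoms: oxalyl chloride, O=C(Cl)C(Cl)=O (its chlorine stays only in 19)
Why: Acylation of the secondary alcohol by the acid chloride with a hindered pyridine base avoids SN2′ displacement of the allylic bromide and keeps the C8 configuration.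

Step 14
Reactants: 20 (2S)-1-[(2R)-2-methyl-3-oxo-5-[(2Z)-4-oxobut-2-en-2-yl]-2,3-dihydrofuran-2-yl]but-3-en-2-yl 2-(bromomethyl)prop-2-enoate
Product: 21 (2Z)-3-[(5R)-5-{[(2S)-4-(bromomethyl)-5-oxo-2,5-dihydrofuran-2-yl]methyl}-5-methyl-4-oxo-4,5-dihydrofuran-2-yl]but-2-enal
Conditions: second-generation Hoveyda–Grubbs catalyst (5 mol %), 1,4-benzoquinone (cat.), toluene, 60 °C
Reagents that add atoms: none
Why: Ring-closing metathesis between the vinyl group and the 1,1-disubstituted acrylate forms the α-(bromomethyl)butenolide with loss of ethene, the trisubstituted and enol-ether alkenes being inert.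

Step 15
Reactants: 21 (2Z)-3-[(5R)-5-{[(2S)-4-(bromomethyl)-5-oxo-2,5-dihydrofuran-2-yl]methyl}-5-methyl-4-oxo-4,5-dihydrofuran-2-yl]but-2-enal
Product: 22 (4Z,6R,7S,8S,10R)-6-hydroxy-1-oxo-3,10-epoxygermacra-2,4,11(13)-trien-12,8-olide
Conditions: CrCl2 (10 equiv), THF, rt, slow addition to 2 mM; then H2O
Reagents that add atoms: none
Why: Intramolecular Nozaki–Hiyama (chromium Barbier) allylation: the allylchromium should add through C7 on the butenolide face anti to the C9 substituent at C8 (trans-fused methylene lactone, C7 arranged as in the target), and the Zimmerman–Traxler chair of the ring-locked allylmetal with the aldehyde residue equatorial should give the anti carbinol, 6R.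

Step 16
Reactants: 23 (2Z)-2-methylbut-2-enoic acid
Product: 24 (2Z)-2-methylbut-2-en-1-ol
Conditions: LiAlH4, Et2O, 0 °C → rt; H2O
Reagents that add atoms: none
Why: Hydride reduction of the carboxylic acid to the primary allylic alcohol leaves the Z trisubstituted alkene untouched.

Step 17
Reactants: 24 (2Z)-2-methylbut-2-en-1-ol
Product: 25 [(2S,3R)-2,3-dimethyloxiran-2-yl]methanol
Conditions: Ti(OiPr)4, L-(+)-diethyl tartrate, t-BuOOH, 4 Å molecular sieves, CH2Cl2, −20 °C
Reagents that add atoms: tert-butyl hydroperoxide, CC(C)(C)OO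
Why: Sharpless asymmetric epoxidation with the L-tartrate sets both oxirane centres by reagent control, the cis relation of the C3 methyl and CH2OH following from the Z alkene.

Step 18
Reactants: 25 [(2S,3R)-2,3-dimethyloxiran-2-yl]methanol
Product: 26 (2R,3R)-2,3-dimethyloxirane-2-carboxylic acid
Conditions: RuCl3 (cat.), NaIO4, CCl4/MeCN/H2O, rt
Reagents that add atoms: sodium periodate, [Na+].[O-]I(=O)(=O)=O
Why: Ruthenium tetroxide oxidation of the primary alcohol to the acid does not touch the oxirane centres (the descriptor at C2 changes only through the priority switch).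

Step 19
Reactants: 22 (4Z,6R,7S,8S,10R)-6-hydroxy-1-oxo-3,10-epoxygermacra-2,4,11(13)-trien-12,8-olide; 26 (2R,3R)-2,3-dimethyloxirane-2-carboxylic acid
Product: 27 (4Z,6S,7R,8S,10R)-1-oxo-3,10-epoxygermacra-2,4,11(13)-trien-12,8-olid-6-yl (2R,3R)-2,3-dimethyloxirane-2-carboxylate
Conditions: PPh3, diisopropyl azodicarboxylate, toluene, 0 °C → rt
Reagents that add atoms: none
Why: Mitsunobu esterification displaces the oxyphosphonium by the carboxylate in an SN2 step, inverting C6 from R to S and so giving the target (the C7 label changes from S to R only through the priority switch on acylation).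

**Compound list**

1 | (2R)-2-ethenyloxirane | C=C[C@@H]1CO1 | starting material
2 | (3S)-hex-1-en-5-yn-3-ol | C=C[C@@H](O)CC#C | intermediate
3 | tert-butyl[(3S)-hex-1-en-5-yn-3-yloxy]dimethylsilane | C=C[C@@H](O[Si](C)(C)C(C)(C)C)CC#C | intermediate
4 | [(1E,4S)-4-(tert-butyldimethylsilyloxy)-2-methylhexa-1,5-dien-1-yl]dimethylalane | C=C[C@@H](O[Si](C)(C)C(C)(C)C)C/C(C)=C/[Al](C)C | intermediate
5 | (2E,5S)-5-(tert-butyldimethylsilyloxy)-3-methylhepta-2,6-dien-1-ol | C=C[C@@H](O[Si](C)(C)C(C)(C)C)C/C(C)=C/CO | intermediate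
6 | [(2R,3R)-3-[(2S)-2-(tert-butyldimethylsilyloxy)but-3-en-1-yl]-3-methyloxiran-2-yl]methanol | C=C[C@@H](O[Si](C)(C)C(C)(C)C)C[C@@]1(C)O[C@@H]1CO | intermediate
7 | (2S,3R)-3-[(2S)-2-(tert-butyldimethylsilyloxy)but-3-en-1-yl]-3-methyloxirane-2-carbaldehyde | C=C[C@@H](O[Si](C)(C)C(C)(C)C)C[C@@]1(C)O[C@@H]1C=O | intermediate
8 | tert-butyl{[(2S)-1-[(2R,3R)-3-ethynyl-2-methyloxiran-2-yl]but-3-en-2-yl]oxy}dimethylsilane | C=C[C@@H](O[Si](C)(C)C(C)(C)C)C[C@@]1(C)O[C@@H]1C#C | intermediate
9 | but-2-yn-1-ol | CC#CCO | starting material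
10 | (2Z)-3-iodobut-2-en-1-ol | OC/C=C(/C)I | intermediate
11 | (2Z)-3-iodobut-2-en-1-yl acetate | CC(=O)OC/C=C(/C)I | intermediate
12 | (2Z)-5-[(2R,3R)-3-[(2S)-2-(tert-butyldimethylsilyloxy)but-3-en-1-yl]-3-methyloxiran-2-yl]-3-methylpent-2-en-4-yn-1-yl acetate | C=C[C@@H](O[Si](C)(C)C(C)(C)C)C[C@@]1(C)O[C@@H]1C#C/C(C)=C\COC(C)=O | intermediate
13 | (2Z,6S,7R,9S)-9-(tert-butyldimethylsilyloxy)-7-hydroxy-6-methoxy-3,7-dimethylundeca-2,10-dien-4-yn-1-yl acetate | C=C[C@@H](O[Si](C)(C)C(C)(C)C)C[C@@](C)(O)[C@@H](OC)C#C/C(C)=C\COC(C)=O | intermediate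
14 | (2Z)-3-[(4S,5R)-5-[(2S)-2-(tert-butyldimethylsilyloxy)but-3-en-1-yl]-4-methoxy-5-methyl-4,5-dihydrofuran-2-yl]but-2-en-1-yl acetate | C=C[C@@H](O[Si](C)(C)C(C)(C)C)C[C@@]1(C)OC(=C[C@@H]1OC)/C(C)=C\COC(C)=O | intermediate
15 | (2Z)-3-[(5R)-5-[(2S)-2-(tert-butyldimethylsilyloxy)but-3-en-1-yl]-5-methyl-4-oxo-4,5-dihydrofuran-2-yl]but-2-en-1-yl acetate | C=C[C@@H](O[Si](C)(C)C(C)(C)C)C[C@@]1(C)OC(=CC1=O)/C(C)=C\COC(C)=O | intermediate
16 | (2R)-2-[(2S)-2-hydroxybut-3-en-1-yl]-5-[(2Z)-4-hydroxybut-2-en-2-yl]-2-methylfuran-3(2H)-one | C=C[C@@H](O)C[C@@]1(C)OC(=CC1=O)/C(C)=C\CO | intermediate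
17 | (2Z)-3-[(5R)-5-[(2S)-2-hydroxybut-3-en-1-yl]-5-methyl-4-oxo-4,5-dihydrofuran-2-yl]but-2-enal | C=C[C@@H](O)C[C@@]1(C)OC(=CC1=O)/C(C)=C\C=O | intermediate
18 | 2-(bromomethyl)prop-2-enoic acid | C=C(CBr)C(=O)O | starting material
19 | 2-(bromomethyl)prop-2-enoyl chloride | C=C(CBr)C(Cl)=O | intermediate
20 | (2S)-1-[(2R)-2-methyl-3-oxo-5-[(2Z)-4-oxobut-2-en-2-yl]-2,3-dihydrofuran-2-yl]but-3-en-2-yl 2-(bromomethyl)prop-2-enoate | C=C[C@@H](OC(=O)C(=C)CBr)C[C@@]1(C)OC(=CC1=O)/C(C)=C\C=O | intermediate
21 | (2Z)-3-[(5R)-5-{[(2S)-4-(bromomethyl)-5-oxo-2,5-dihydrofuran-2-yl]methyl}-5-methyl-4-oxo-4,5-dihydrofuran-2-yl]but-2-enal | O=C1O[C@@H](C[C@@]2(C)OC(=CC2=O)/C(C)=C\C=O)C=C1CBr | intermediate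
22 | (4Z,6R,7S,8S,10R)-6-hydroxy-1-oxo-3,10-epoxygermacra-2,4,11(13)-trien-12,8-olide (C6 epimer of the carbinol of 27; C7 arranged in space as in 27) | C=C1C(=O)O[C@H]2C[C@@]3(C)OC(=CC3=O)/C(C)=C\[C@@H](O)[C@H]12 | intermediate
23 | (2Z)-2-methylbut-2-enoic acid (angelic acid) | C/C=C(/C)C(=O)O | starting material
24 | (2Z)-2-methylbut-2-en-1-ol | C/C=C(/C)CO | intermediate
25 | [(2S,3R)-2,3-dimethyloxiran-2-yl]methanol | OC[C@]1(C)O[C@@H]1C | intermediate
26 | (2R,3R)-2,3-dimethyloxirane-2-carboxylic acid | OC(=O)[C@]1(C)O[C@@H]1C | intermediate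
27 | (4Z,6S,7R,8S,10R)-1-oxo-3,10-epoxygermacra-2,4,11(13)-trien-12,8-olid-6-yl (2R,3R)-2,3-dimethyloxirane-2-carboxylate (CNP0258430.3) | C=C1C(=O)O[C@H]2C[C@@]3(C)OC(=CC3=O)/C(C)=C\[C@H](OC(=O)[C@]3(C)O[C@@H]3C)[C@H]12 | target

**Step count.** Total: 19 steps. Longest linear sequence: 14 steps (steps 1–5, 8–15 and 19).

**Steps most likely to fail**

Step 9. Methanol may open the oxirane at the tertiary carbon C10 instead of the propargylic C1, or the acid-labile dihydrofuran may isomerize, so that little 14 forms. Fallback: the oxirane is opened earlier and under SN2 control. Compound 8 is heated with NaOMe in MeOH (attack at the less substituted, propargylic carbon) to give (3S,4R,6S)-6-(tert-butyldimethylsilyloxy)-3-methoxy-4-methyloct-7-en-1-yn-4-ol F1. Sonogashira coupling of this with 11 under the conditions of step 8 gives 13, now isolated. Compound 13 is then closed by 5-endo-dig hydroalkoxylation (Ph3PAuNTf2, CH2Cl2, no methanol) and the route is rejoined at 14.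

Step 15. The tether may force the aldehyde residue into the axial position of the cyclic transition state, so that bond formation takes place on the other face of the aldehyde. Fallback: the macrocyclization of 21 then gives the 6S alcohol (4Z,6S,7S,8S,10R)-6-hydroxy-1-oxo-3,10-epoxygermacra-2,4,11(13)-trien-12,8-olide F2. This is acylated with 26 with retention (Yamaguchi esterification: 2,4,6-trichlorobenzoyl chloride, Et3N, DMAP, toluene) and the route is rejoined at 27, the inversion of step 19 being dropped.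

Step 19. At the hindered allylic carbinol the oxyphosphonium may undergo SN2′ attack at C4 or elimination instead of clean inversion. Fallback: 22 is oxidized with Dess–Martin periodinane to the C6 ketone (4Z,7R,8S,10R)-1,6-dioxo-3,10-epoxygermacra-2,4,11(13)-trien-12,8-olide F3. The ketone is reduced with reagent control (CBS oxazaborolidine with catecholborane, using the catalyst enantiomer that delivers hydride to the face giving the 6S carbinol; 1,2-selective, so the methylene lactone is spared) to the 6S alcohol F2. Yamaguchi esterification with 26 as above then gives 27.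

**Further compounds**

F1 | step 9 | (3S,4R,6S)-6-(tert-butyldimethylsilyloxy)-3-methoxy-4-methyloct-7-en-1-yn-4-ol | C=C[C@@H](O[Si](C)(C)C(C)(C)C)C[C@@](C)(O)[C@@H](OC)C#C
F2 | step 15 | (4Z,6S,7S,8S,10R)-6-hydroxy-1-oxo-3,10-epoxygermacra-2,4,11(13)-trien-12,8-olide | C=C1C(=O)O[C@H]2C[C@@]3(C)OC(=CC3=O)/C(C)=C\[C@H](O)[C@H]12
F3 | step 19 | (4Z,7R,8S,10R)-1,6-dioxo-3,10-epoxygermacra-2,4,11(13)-trien-12,8-olide | C=C1C(=O)O[C@H]2C[C@@]3(C)OC(=CC3=O)/C(C)=C\C(=O)[C@H]12
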